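**Retrosynthetic overview**

1. The target is reached by a last peracid epoxidation of the 1(10)E alkene, after esterifying a 3β,8β-dihydroxy heliangolide core (C3 isovalerate, C8 (2S,3S)-epoxyangelate).
2. The ten-membered carbocycle is closed at C3–C4 by an intramolecular Nozaki–Hiyama–Kishi addition of a (Z)-vinyl iodide to an aldehyde; C3 is then fixed by oxidation and CBS reduction.
3. The α-methylene comes from Mannich methylenation of the γ-lactone, the (Z)-vinyl iodide from a Stork–Zhao olefination, and the C8 carbinol from Felkin–Anh reduction of an unmasked ketone.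
4. Key union: intermolecular Michael addition of a lithiated 2-alkyl-1,3-dithiane (C8–C10, C1–C3) to (S)-5-(trityloxymethyl)butenolide (C5–C7, C11, C12) forms C7–C8 trans to C6.
5. Ring order: γ-lactone (from the butenolide), then the ten-membered carbocycle, then the 1,10-oxirane; the side-chain oxirane acid is made separately from angelic acid by Sharpless epoxidation.

Assumption: angelic acid and (5S)-5-(hydroxymethyl)furan-2(5H)-one are taken as catalogue chemicals; locants C1–C15 are germacrane numbering of the target (lactone C12–O–C6, esters on C3 and C8, oxirane C1–C10, C14 on C10, C15 on C4).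

**Fragment C: the oxirane acid**

Step 1
Reactants: 1 angelic acid, (2Z)-2-methylbut-2-enoic acid
Product: 2 (2Z)-2-methylbut-2-en-1-ol
Conditions: LiAlH4, Et2O, 0 °C to rt; then H2O, aq NaOH
Reagents that add atoms: none
Why: Hydride reduction of the carboxylic acid by LiAlH4 gives the allylic alcohol, and the trisubstituted alkene is not reduced and keeps its Z geometry.

Step 2
Reactants: 2 (2Z)-2-methylbut-2-en-1-ol
Product: 3 [(2R,3S)-2,3-dimethyloxiran-2-yl]methanol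
Conditions: Ti(OiPr)4 (10 mol %), D-(−)-diethyl tartrate (12 mol %), t-BuOOH, 4 Å molecular sieves, CH2Cl2, −20 °C
Reagents that add atoms: tert-butyl hydroperoxide, CC(C)(C)OO
Why: Sharpless–Katsuki asymmetric epoxidation, in which the D-(−)-tartrate titanium complex delivers oxygen to the face that gives the (2R,3S) epoxy alcohol and syn addition keeps CH2OH cis to the C3 methyl.

Step 3
Reactants: 3 [(2R,3S)-2,3-dimethyloxiran-2-yl]methanol
Product: 4 (2S,3S)-2,3-dimethyloxirane-2-carboxylic acid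
Conditions: TEMPO (10 mol %), PhI(OAc)2 (2.2 equiv), MeCN/H2O (1:1), rt
Reagents that add atoms: water, O
Why: TEMPO/oxoammonium oxidation of the primary alcohol through the aldehyde hydrate gives the acid without touching the oxirane; the C2 descriptor changes from R to S only because CO2H now outranks C3.

**Fragment B: the dithiane (C8–C10, C1–C3)**

Step 4
Reactants: 5 propane-1,3-diol
Product: 6 3-[(4-methoxyphenyl)methoxy]propan-1-ol
Conditions: NaH (1 equiv), 4-MeOC6H4CH2Cl, Bu4NI (cat.), THF, 0 °C to rt (diol in excess)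
Reagents that add atoms: 4-methoxybenzyl chloride, COc1ccc(CCl)cc1
Why: Williamson etherification of the mono-alkoxide, with excess diol keeping the reaction at the mono-ether.

Step 5
Reactants: 6 3-[(4-methoxyphenyl)methoxy]propan-1-ol
Product: 7 3-[(4-methoxyphenyl)methoxy]propanal
Conditions: TEMPO (10 mol %), PhI(OAc)2 (1.1 equiv), CH2Cl2, rt
Reagents that add atoms: none
Why: TEMPO-catalysed oxidation in anhydrous CH2Cl2 stops at the aldehyde and leaves the benzylic ether alone.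

Step 6
Reactants: 7 3-[(4-methoxyphenyl)methoxy]propanal
Product: 8 ethyl (2E)-5-[(4-methoxyphenyl)methoxy]-2-methylpent-2-enoate
Conditions: Ph3P=C(Me)CO2Et, CH2Cl2, rt
Reagents that add atoms: ethyl 2-(triphenylphosphoranylidene)propanoate, CCOC(=O)C(C)=P(c1ccccc1)(c1ccccc1)c1ccccc1
Why: Wittig olefination with a stabilised ylide gives the (E)-trisubstituted enoate, which fixes the later 1(10)E geometry.

Step 7
Reactants: 8 ethyl (2E)-5-[(4-methoxyphenyl)methoxy]-2-methylpent-2-enoate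
Product: 9 (2E)-5-[(4-methoxyphenyl)methoxy]-2-methylpent-2-en-1-ol
Conditions: i-Bu2AlH (2.2 equiv), CH2Cl2, −78 °C; aq potassium sodium tartrate
Reagents that add atoms: none
Why: 1,2-Reduction of the enoate by i-Bu2AlH gives the allylic alcohol with the alkene geometry unchanged.

Step 8
Reactants: 9 (2E)-5-[(4-methoxyphenyl)methoxy]-2-methylpent-2-en-1-ol
Product: 10 1-({[(3E)-5-bromo-4-methylpent-3-en-1-yl]oxy}methyl)-4-methoxybenzene
Conditions: CBr4, PPh3, CH2Cl2, 0 °C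
Reagents that add atoms: carbon tetrabromide, BrC(Br)(Br)Br
Why: Appel bromination of the primary allylic alcohol proceeds by SN2 at carbon without allylic transposition.

Step 9
Reactants: 11 1,3-dithiane; 10 1-({[(3E)-5-bromo-4-methylpent-3-en-1-yl]oxy}methyl)-4-methoxybenzene
Product: 13 2-{(2E)-5-[(4-methoxyphenyl)methoxy]-2-methylpent-2-en-1-yl}-1,3-dithiane, via 2-lithio-1,3-dithiane 12 (not isolated)
Conditions: n-BuLi, THF, −30 °C; then 10, −78 to 0 °C
Reagents that add atoms: none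
Why: Corey–Seebach alkylation, in which the dithiane anion displaces the primary allylic bromide by SN2 and the E alkene is retained; the dithiane carbon becomes C8.

**Fragment A: the butenolide (C5–C7, C11, C12)**

Step 10
Reactants: 14 (5S)-5-(hydroxymethyl)furan-2(5H)-one
Product: 15 (5S)-5-[(triphenylmethoxy)methyl]furan-2(5H)-one
Conditions: Ph3CCl, Et3N, DMAP (cat.), CH2Cl2, rt
Reagents that add atoms: trityl chloride, ClC(c1ccccc1)(c1ccccc1)c1ccccc1
Why: Tritylation of the primary alcohol installs a bulky group that shields one face of the butenolide; the existing stereocentre (later C6) is untouched.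

**Fragment union and endgame**

Step 11
Reactants: 13 2-{(2E)-5-[(4-methoxyphenyl)methoxy]-2-methylpent-2-en-1-yl}-1,3-dithiane; 15 (5S)-5-[(triphenylmethoxy)methyl]furan-2(5H)-one
Product: 18 (4S,5S)-4-(2-{(2E)-5-[(4-methoxyphenyl)methoxy]-2-methylpent-2-en-1-yl}-1,3-dithian-2-yl)-5-[(triphenylmethoxy)methyl]oxolan-2-one, via lithiated dithiane 16 (not isolated), via lithium enolate 17 (not isolated)
Conditions: n-BuLi, THF, −25 °C; HMPA, −78 °C; then 15, −78 °C; AcOH quench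
Reagents that add atoms: none
Why: Intermolecular Michael addition of the Corey–Seebach acyl-anion equivalent to the butenolide, with HMPA steering it to the 1,4 mode; the nucleophile enters anti to the CH2OCPh3 group, so C7 is set trans to C6.

Step 12
Reactants: 18 (4S,5S)-4-(2-{(2E)-5-[(4-methoxyphenyl)methoxy]-2-methylpent-2-en-1-yl}-1,3-dithian-2-yl)-5-[(triphenylmethoxy)methyl]oxolan-2-one
Product: 19 (4S,5S)-4-{(3E)-6-[(4-methoxyphenyl)methoxy]-3-methylhex-3-enoyl}-5-[(triphenylmethoxy)methyl]oxolan-2-one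
Conditions: MeI, CaCO3, MeCN/H2O (9:1), 45 °C
Reagents that add atoms: water, O
Why: S-Methylation and buffered hydrolysis of the dithiane unmask the C8 ketone under near-neutral conditions that do not isomerise the β,γ-alkene or epimerise the trans lactone.

Step 13
Reactants: 19 (4S,5S)-4-{(3E)-6-[(4-methoxyphenyl)methoxy]-3-methylhex-3-enoyl}-5-[(triphenylmethoxy)methyl]oxolan-2-one
Product: 20 (4R,5S)-4-{(1R,3E)-1-hydroxy-6-[(4-methoxyphenyl)methoxy]-3-methylhex-3-en-1-yl}-5-[(triphenylmethoxy)methyl]oxolan-2-one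
Conditions: LiBH(s-Bu)3, THF, −78 °C; H2O quench at −78 °C
Reagents that add atoms: none
Why: Felkin–Anh reduction by a bulky, non-chelating hydride, which attacks anti to the more substituted ring bond C7–C6 and so sets C8 as R (8β-OH); the lactone is not reduced at −78 °C.

Step 14
Reactants: 20 (4R,5S)-4-{(1R,3E)-1-hydroxy-6-[(4-methoxyphenyl)methoxy]-3-methylhex-3-en-1-yl}-5-[(triphenylmethoxy)methyl]oxolan-2-one
Product: 21 (4S,5S)-4-{(1R,3E)-1-[tert-butyl(dimethyl)silyl]oxy-6-[(4-methoxyphenyl)methoxy]-3-methylhex-3-en-1-yl}-5-[(triphenylmethoxy)methyl]oxolan-2-one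
Conditions: t-BuMe2SiOTf, 2,6-lutidine, CH2Cl2, −78 to 0 °C
Reagents that add atoms: tert-butyldimethylsilyl trifluoromethanesulfonate, CC(C)(C)[Si](C)(C)OS(=O)(=O)C(F)(F)F
Why: Silylation of the hindered secondary alcohol with the silyl triflate protects C8–OH and blocks translactonisation; no stereocentre changes.

Step 15
Reactants: 21 (4S,5S)-4-{(1R,3E)-1-[tert-butyl(dimethyl)silyl]oxy-6-[(4-methoxyphenyl)methoxy]-3-methylhex-3-en-1-yl}-5-[(triphenylmethoxy)methyl]oxolan-2-one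
Product: 22 (4S,5S)-4-{(1R,3E)-1-[tert-butyl(dimethyl)silyl]oxy-6-[(4-methoxyphenyl)methoxy]-3-methylhex-3-en-1-yl}-5-(hydroxymethyl)oxolan-2-one
Conditions: camphorsulfonic acid (cat.), MeOH/CH2Cl2 (1:1), 0 °C to rt
Reagents that add atoms: none
Why: Acid-catalysed solvolysis removes the trityl ether far faster than the hindered secondary silyl ether or the 4-methoxybenzyl ether.

Step 16
Reactants: 22 (4S,5S)-4-{(1R,3E)-1-[tert-butyl(dimethyl)silyl]oxy-6-[(4-methoxyphenyl)methoxy]-3-methylhex-3-en-1-yl}-5-(hydroxymethyl)oxolan-2-one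
Product: 23 (2S,3S)-3-{(1R,3E)-1-[tert-butyl(dimethyl)silyl]oxy-6-[(4-methoxyphenyl)methoxy]-3-methylhex-3-en-1-yl}-5-oxooxolane-2-carbaldehyde
Conditions: Dess–Martin periodinane, NaHCO3, CH2Cl2, 0 °C
Reagents that add atoms: none
Why: Dess–Martin oxidation gives the C5 aldehyde under buffered, non-basic conditions, so C6 is not epimerised; the aldehyde is used at once.

Step 17
Reactants: 23 (2S,3S)-3-{(1R,3E)-1-[tert-butyl(dimethyl)silyl]oxy-6-[(4-methoxyphenyl)methoxy]-3-methylhex-3-en-1-yl}-5-oxooxolane-2-carbaldehyde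
Product: 24 (4S,5S)-4-{(1R,3E)-1-[tert-butyl(dimethyl)silyl]oxy-6-[(4-methoxyphenyl)methoxy]-3-methylhex-3-en-1-yl}-5-[(1Z)-2-iodoprop-1-en-1-yl]oxolan-2-one
Conditions: [Ph3PEt]I, n-BuLi, THF, rt; I2, −78 °C; NaN(SiMe3)2, −20 °C; then 23, −78 °C
Reagents that add atoms: (1-iodoethylidene)triphenylphosphorane (made in the flask), CC(I)=P(c1ccccc1)(c1ccccc1)c1ccccc1
Why: Stork–Zhao variant of the Wittig olefination, in which the unstabilised α-iodo ylide gives the (Z)-2-iodoalkene (iodine cis to C6), i.e. the 4Z geometry, and brings in C4 and C15.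

Step 18
Reactants: 24 (4S,5S)-4-{(1R,3E)-1-[tert-butyl(dimethyl)silyl]oxy-6-[(4-methoxyphenyl)methoxy]-3-methylhex-3-en-1-yl}-5-[(1Z)-2-iodoprop-1-en-1-yl]oxolan-2-one
Product: 26 (3R,4S,5S)-3-[(dimethylamino)methyl]-4-{(1R,3E)-1-[tert-butyl(dimethyl)silyl]oxy-6-[(4-methoxyphenyl)methoxy]-3-methylhex-3-en-1-yl}-5-[(1Z)-2-iodoprop-1-en-1-yl]oxolan-2-one, via lithium enolate 25 (not isolated)
Conditions: LiN(i-Pr)2 (commercial solution), THF, −78 °C; then [Me2N=CH2]I, −78 °C to rt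
Reagents that add atoms: N,N-dimethylmethyleneiminium iodide (Eschenmoser's salt), C[N+](C)=C.[I-]
Why: Mannich reaction of the lithium lactone enolate with Eschenmoser's salt introduces C13; the electrophile adds anti to the C7 side chain, and this new centre is removed in the next step.

Step 19
Reactants: 26 (3R,4S,5S)-3-[(dimethylamino)methyl]-4-{(1R,3E)-1-[tert-butyl(dimethyl)silyl]oxy-6-[(4-methoxyphenyl)methoxy]-3-methylhex-3-en-1-yl}-5-[(1Z)-2-iodoprop-1-en-1-yl]oxolan-2-one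
Product: 28 (4S,5S)-4-{(1R,3E)-1-[tert-butyl(dimethyl)silyl]oxy-6-[(4-methoxyphenyl)methoxy]-3-methylhex-3-en-1-yl}-5-[(1Z)-2-iodoprop-1-en-1-yl]-3-methylideneoxolan-2-one, via trimethylammonium iodide 27 (not isolated)
Conditions: MeI, MeOH, rt; then aq NaHCO3, CH2Cl2, rt
Reagents that add atoms: none
Why: N-Methylation followed by mild-base Hofmann-type (E1cB) elimination of trimethylamine unveils the α-methylene lactone without affecting the vinyl iodide or silyl ether.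

Step 20
Reactants: 28 (4S,5S)-4-{(1R,3E)-1-[tert-butyl(dimethyl)silyl]oxy-6-[(4-methoxyphenyl)methoxy]-3-methylhex-3-en-1-yl}-5-[(1Z)-2-iodoprop-1-en-1-yl]-3-methylideneoxolan-2-one
Product: 29 (4S,5S)-4-{(1R,3E)-1-[tert-butyl(dimethyl)silyl]oxy-6-hydroxy-3-methylhex-3-en-1-yl}-5-[(1Z)-2-iodoprop-1-en-1-yl]-3-methylideneoxolan-2-one
Conditions: DDQ, CH2Cl2/pH 7 buffer (10:1), 0 °C
Reagents that add atoms: none
Why: Oxidative cleavage of the electron-rich 4-methoxybenzyl ether by DDQ frees the C3 primary alcohol; the silyl ether, vinyl iodide and electron-poor alkenes are inert.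

Step 21
Reactants: 29 (4S,5S)-4-{(1R,3E)-1-[tert-butyl(dimethyl)silyl]oxy-6-hydroxy-3-methylhex-3-en-1-yl}-5-[(1Z)-2-iodoprop-1-en-1-yl]-3-methylideneoxolan-2-one
Product: 30 (4S,5S)-4-{(1R,3E)-1-[tert-butyl(dimethyl)silyl]oxy-3-methyl-6-oxohex-3-en-1-yl}-5-[(1Z)-2-iodoprop-1-en-1-yl]-3-methylideneoxolan-2-one
Conditions: Dess–Martin periodinane, NaHCO3, CH2Cl2, 0 °C; used crude
Reagents that add atoms: none
Why: Buffered Dess–Martin oxidation gives the β,γ-unsaturated aldehyde without migration of the alkene into conjugation.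

Step 22
Reactants: 30 (4S,5S)-4-{(1R,3E)-1-[tert-butyl(dimethyl)silyl]oxy-3-methyl-6-oxohex-3-en-1-yl}-5-[(1Z)-2-iodoprop-1-en-1-yl]-3-methylideneoxolan-2-one
Product: 31 8β-[tert-butyl(dimethyl)silyl]oxy-3-hydroxygermacra-1(10)E,4Z,11(13)-trien-12,6α-olide (6R,7S,8R; both C3 epimers)
Conditions: CrCl2 (10 equiv), NiCl2 (2 mol %), DMSO, rt, 2 mM, slow addition of 30
Reagents that add atoms: none
Why: Intramolecular Nozaki–Hiyama–Kishi reaction, in which zerovalent nickel inserts into the C–I bond with retention and the vinyl group passes to trivalent chromium, which adds only to the aldehyde and closes the ten-membered ring at C3–C4; C3 forms unselectively and is corrected in steps 23 and 24.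

Step 23
Reactants: 31 8β-[tert-butyl(dimethyl)silyl]oxy-3-hydroxygermacra-1(10)E,4Z,11(13)-trien-12,6α-olide (both C3 epimers)
Product: 32 (6R,7S,8R)-8β-[tert-butyl(dimethyl)silyl]oxy-3-oxogermacra-1(10)E,4Z,11(13)-trien-12,6α-olide
Conditions: Dess–Martin periodinane, NaHCO3, CH2Cl2, 0 °C
Reagents that add atoms: none
Why: Dess–Martin oxidation of the allylic alcohols converges both C3 epimers on one (Z)-enone.

Step 24
Reactants: 32 (6R,7S,8R)-8β-[tert-butyl(dimethyl)silyl]oxy-3-oxogermacra-1(10)E,4Z,11(13)-trien-12,6α-olide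
Product: 33 (3S,6R,7S,8R)-8β-[tert-butyl(dimethyl)silyl]oxy-3β-hydroxygermacra-1(10)E,4Z,11(13)-trien-12,6α-olide
Conditions: (R)-2-methyl-CBS-oxazaborolidine (1 equiv), catecholborane, toluene, −78 °C; aq NaHCO3 work-up
Reagents that add atoms: none
Why: Corey–Bakshi–Shibata reduction, in which the alkenyl side (C4) acts as the large group and the (R)-catalyst delivers hydride to the face that gives the (3S) allylic alcohol by reagent control; catecholborane spares the lactone and alkenes.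

Step 25
Reactants: 33 (3S,6R,7S,8R)-8β-[tert-butyl(dimethyl)silyl]oxy-3β-hydroxygermacra-1(10)E,4Z,11(13)-trien-12,6α-olide
Product: 34 (3S,6R,7S,8R)-8β-[tert-butyl(dimethyl)silyl]oxy-3β-(3-methylbutanoyloxy)germacra-1(10)E,4Z,11(13)-trien-12,6α-olide
Conditions: (i-PrCH2CO)2O, Et3N, DMAP (cat.), CH2Cl2, 0 °C to rt
Reagents that add atoms: 3-methylbutanoic anhydride, CC(C)CC(=O)OC(=O)CC(C)C
Why: DMAP-catalysed acylation of the only free hydroxyl installs the C3 isovalerate with retention at C3.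

Step 26
Reactants: 34 (3S,6R,7S,8R)-8β-[tert-butyl(dimethyl)silyl]oxy-3β-(3-methylbutanoyloxy)germacra-1(10)E,4Z,11(13)-trien-12,6α-olide
Product: 35 (3S,6R,7R,8R)-8β-hydroxy-3β-(3-methylbutanoyloxy)germacra-1(10)E,4Z,11(13)-trien-12,6α-olide
Conditions: HF·pyridine, pyridine/THF, 0 °C to rt
Reagents that add atoms: none
Why: Buffered fluoride desilylation frees C8–OH under mildly acidic conditions that avoid ester migration, translactonisation and Michael addition to the methylene lactone.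

Step 27
Reactants: 35 (3S,6R,7R,8R)-8β-hydroxy-3β-(3-methylbutanoyloxy)germacra-1(10)E,4Z,11(13)-trien-12,6α-olide; 4 (2S,3S)-2,3-dimethyloxirane-2-carboxylic acid
Product: 37 (3S,6R,7R,8R)-8β-[(2S,3S)-2,3-dimethyloxirane-2-carbonyloxy]-3β-(3-methylbutanoyloxy)germacra-1(10)E,4Z,11(13)-trien-12,6α-olide, via mixed anhydride 36 (not isolated)
Conditions: 4, 2,4,6-Cl3C6H2COCl, Et3N, toluene, rt; then 35, DMAP, rt
Reagents that add atoms: none
Why: Yamaguchi esterification through the mixed anhydride couples the α-quaternary acid to the hindered secondary alcohol with retention at C8 and no epimerisable centre in the acid; any diastereomer from residual enantiomer of 4 is removed by chromatography.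

Step 28
Reactants: 37 (3S,6R,7R,8R)-8β-[(2S,3S)-2,3-dimethyloxirane-2-carbonyloxy]-3β-(3-methylbutanoyloxy)germacra-1(10)E,4Z,11(13)-trien-12,6α-olide
Product: 38 (1R,3S,6R,7R,8R,10R)-1β,10α-epoxy-8β-[(2S,3S)-2,3-dimethyloxirane-2-carbonyloxy]-3β-(3-methylbutanoyloxy)germacra-4Z,11(13)-dien-12,6α-olide (CNP0167461.1)
Conditions: m-CPBA (1.1 equiv), NaHCO3, CH2Cl2, 0 °C
Reagents that add atoms: 3-chloroperoxybenzoic acid, OOC(=O)c1cccc(Cl)c1
Why: Prilezhaev epoxidation of the only electron-rich alkene (C4=C5 carries two allylic acyloxy groups, C11=C13 is conjugated); attack on the exposed outer face of the 1(10)E bond is expected to give the trans (1R,10R) oxirane, as is usual for 1(10)E-germacranolides, while NaHCO3 suppresses acid-induced transannular cyclisation.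

**Compound list**

1 | angelic acid, (2Z)-2-methylbut-2-enoic acid | C/C=C(/C)C(=O)O | starting material
2 | (2Z)-2-methylbut-2-en-1-ol | C/C=C(/C)CO | intermediate
3 | [(2R,3S)-2,3-dimethyloxiran-2-yl]methanol | OC[C@@]1(C)O[C@H]1C | intermediate
4 | (2S,3S)-2,3-dimethyloxirane-2-carboxylic acid | OC(=O)[C@@]1(C)O[C@H]1C | intermediate
5 | propane-1,3-diol | OCCCO | starting material
6 | 3-[(4-methoxyphenyl)methoxy]propan-1-ol | COc1ccc(COCCCO)cc1 | intermediate
7 | 3-[(4-methoxyphenyl)methoxy]propanal | COc1ccc(COCCC=O)cc1 | intermediate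
8 | ethyl (2E)-5-[(4-methoxyphenyl)methoxy]-2-methylpent-2-enoate | CCOC(=O)/C(C)=C/CCOCc1ccc(OC)cc1 | intermediate
9 | (2E)-5-[(4-methoxyphenyl)methoxy]-2-methylpent-2-en-1-ol | OC/C(C)=C/CCOCc1ccc(OC)cc1 | intermediate
10 | 1-({[(3E)-5-bromo-4-methylpent-3-en-1-yl]oxy}methyl)-4-methoxybenzene | BrC/C(C)=C/CCOCc1ccc(OC)cc1 | intermediate
11 | 1,3-dithiane | C1CSCSC1 | starting material
12 | 2-lithio-1,3-dithiane | [Li]C1SCCCS1 | intermediate
13 | 2-{(2E)-5-[(4-methoxyphenyl)methoxy]-2-methylpent-2-en-1-yl}-1,3-dithiane | COc1ccc(COCC/C=C(\C)CC2SCCCS2)cc1 | intermediate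
14 | (5S)-5-(hydroxymethyl)furan-2(5H)-one | O=C1O[C@H](CO)C=C1 | starting material
15 | (5S)-5-[(triphenylmethoxy)methyl]furan-2(5H)-one | O=C1O[C@H](COC(c2ccccc2)(c2ccccc2)c2ccccc2)C=C1 | intermediate
16 | lithiated dithiane (2-lithio derivative of 13) | COc1ccc(COCC/C=C(\C)CC2([Li])SCCCS2)cc1 | intermediate
17 | lithium enolate of 18 (lithium ketene acetal of the lactone) | [Li]OC1=C[C@H](C2(C/C(C)=C/CCOCc3ccc(OC)cc3)SCCCS2)[C@@H](COC(c2ccccc2)(c2ccccc2)c2ccccc2)O1 | intermediate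
18 | (4S,5S)-4-(2-{(2E)-5-[(4-methoxyphenyl)methoxy]-2-methylpent-2-en-1-yl}-1,3-dithian-2-yl)-5-[(triphenylmethoxy)methyl]oxolan-2-one | O=C1O[C@H](COC(c2ccccc2)(c2ccccc2)c2ccccc2)[C@@H](C2(C/C(C)=C/CCOCc3ccc(OC)cc3)SCCCS2)C1 | intermediate
19 | (4S,5S)-4-{(3E)-6-[(4-methoxyphenyl)methoxy]-3-methylhex-3-enoyl}-5-[(triphenylmethoxy)methyl]oxolan-2-one | O=C1O[C@H](COC(c2ccccc2)(c2ccccc2)c2ccccc2)[C@@H](C(=O)C/C(C)=C/CCOCc2ccc(OC)cc2)C1 | intermediate
20 | (4R,5S)-4-{(1R,3E)-1-hydroxy-6-[(4-methoxyphenyl)methoxy]-3-methylhex-3-en-1-yl}-5-[(triphenylmethoxy)methyl]oxolan-2-one | O=C1O[C@H](COC(c2ccccc2)(c2ccccc2)c2ccccc2)[C@@H]([C@H](O)C/C(C)=C/CCOCc2ccc(OC)cc2)C1 | intermediate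
21 | (4S,5S)-4-{(1R,3E)-1-[tert-butyl(dimethyl)silyl]oxy-6-[(4-methoxyphenyl)methoxy]-3-methylhex-3-en-1-yl}-5-[(triphenylmethoxy)methyl]oxolan-2-one | O=C1O[C@H](COC(c2ccccc2)(c2ccccc2)c2ccccc2)[C@@H]([C@H](O[Si](C)(C)C(C)(C)C)C/C(C)=C/CCOCc2ccc(OC)cc2)C1 | intermediate
22 | (4S,5S)-4-{(1R,3E)-1-[tert-butyl(dimethyl)silyl]oxy-6-[(4-methoxyphenyl)methoxy]-3-methylhex-3-en-1-yl}-5-(hydroxymethyl)oxolan-2-one | O=C1O[C@H](CO)[C@@H]([C@H](O[Si](C)(C)C(C)(C)C)C/C(C)=C/CCOCc2ccc(OC)cc2)C1 | intermediate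
23 | (2S,3S)-3-{(1R,3E)-1-[tert-butyl(dimethyl)silyl]oxy-6-[(4-methoxyphenyl)methoxy]-3-methylhex-3-en-1-yl}-5-oxooxolane-2-carbaldehyde | O=C1O[C@H](C=O)[C@@H]([C@H](O[Si](C)(C)C(C)(C)C)C/C(C)=C/CCOCc2ccc(OC)cc2)C1 | intermediate
24 | (4S,5S)-4-{(1R,3E)-1-[tert-butyl(dimethyl)silyl]oxy-6-[(4-methoxyphenyl)methoxy]-3-methylhex-3-en-1-yl}-5-[(1Z)-2-iodoprop-1-en-1-yl]oxolan-2-one | O=C1O[C@H](/C=C(/C)I)[C@@H]([C@H](O[Si](C)(C)C(C)(C)C)C/C(C)=C/CCOCc2ccc(OC)cc2)C1 | intermediate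
25 | lithium enolate of 24 | [Li]OC1=C[C@H]([C@H](O[Si](C)(C)C(C)(C)C)C/C(C)=C/CCOCc2ccc(OC)cc2)[C@@H](/C=C(/C)I)O1 | intermediate
26 | (3R,4S,5S)-3-[(dimethylamino)methyl]-4-{(1R,3E)-1-[tert-butyl(dimethyl)silyl]oxy-6-[(4-methoxyphenyl)methoxy]-3-methylhex-3-en-1-yl}-5-[(1Z)-2-iodoprop-1-en-1-yl]oxolan-2-one | O=C1O[C@H](/C=C(/C)I)[C@@H]([C@H](O[Si](C)(C)C(C)(C)C)C/C(C)=C/CCOCc2ccc(OC)cc2)[C@@H]1CN(C)C | intermediate
27 | trimethylammonium iodide of 26 (N-methylated Mannich base) | O=C1O[C@H](/C=C(/C)I)[C@@H]([C@H](O[Si](C)(C)C(C)(C)C)C/C(C)=C/CCOCc2ccc(OC)cc2)[C@@H]1C[N+](C)(C)C.[I-] | intermediate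
28 | (4S,5S)-4-{(1R,3E)-1-[tert-butyl(dimethyl)silyl]oxy-6-[(4-methoxyphenyl)methoxy]-3-methylhex-3-en-1-yl}-5-[(1Z)-2-iodoprop-1-en-1-yl]-3-methylideneoxolan-2-one | C=C1C(=O)O[C@H](/C=C(/C)I)[C@H]1[C@H](O[Si](C)(C)C(C)(C)C)C/C(C)=C/CCOCc1ccc(OC)cc1 | intermediate
29 | (4S,5S)-4-{(1R,3E)-1-[tert-butyl(dimethyl)silyl]oxy-6-hydroxy-3-methylhex-3-en-1-yl}-5-[(1Z)-2-iodoprop-1-en-1-yl]-3-methylideneoxolan-2-one | C=C1C(=O)O[C@H](/C=C(/C)I)[C@H]1[C@H](O[Si](C)(C)C(C)(C)C)C/C(C)=C/CCO | intermediate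
30 | (4S,5S)-4-{(1R,3E)-1-[tert-butyl(dimethyl)silyl]oxy-3-methyl-6-oxohex-3-en-1-yl}-5-[(1Z)-2-iodoprop-1-en-1-yl]-3-methylideneoxolan-2-one | C=C1C(=O)O[C@H](/C=C(/C)I)[C@H]1[C@H](O[Si](C)(C)C(C)(C)C)C/C(C)=C/CC=O | intermediate
31 | 8β-[tert-butyl(dimethyl)silyl]oxy-3-hydroxygermacra-1(10)E,4Z,11(13)-trien-12,6α-olide (6R,7S,8R; both C3 epimers, C3 left undefined) | C=C1C(=O)O[C@@H]2/C=C(/C)C(O)C/C=C(\C)C[C@@H](O[Si](C)(C)C(C)(C)C)[C@@H]12 | intermediate
32 | (6R,7S,8R)-8β-[tert-butyl(dimethyl)silyl]oxy-3-oxogermacra-1(10)E,4Z,11(13)-trien-12,6α-olide | C=C1C(=O)O[C@@H]2/C=C(/C)C(=O)C/C=C(\C)C[C@@H](O[Si](C)(C)C(C)(C)C)[C@@H]12 | intermediate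
33 | (3S,6R,7S,8R)-8β-[tert-butyl(dimethyl)silyl]oxy-3β-hydroxygermacra-1(10)E,4Z,11(13)-trien-12,6α-olide | C=C1C(=O)O[C@@H]2/C=C(/C)[C@@H](O)C/C=C(\C)C[C@@H](O[Si](C)(C)C(C)(C)C)[C@@H]12 | intermediate
34 | (3S,6R,7S,8R)-8β-[tert-butyl(dimethyl)silyl]oxy-3β-(3-methylbutanoyloxy)germacra-1(10)E,4Z,11(13)-trien-12,6α-olide | C=C1C(=O)O[C@@H]2/C=C(/C)[C@@H](OC(=O)CC(C)C)C/C=C(\C)C[C@@H](O[Si](C)(C)C(C)(C)C)[C@@H]12 | intermediate
35 | (3S,6R,7R,8R)-8β-hydroxy-3β-(3-methylbutanoyloxy)germacra-1(10)E,4Z,11(13)-trien-12,6α-olide | C=C1C(=O)O[C@@H]2/C=C(/C)[C@@H](OC(=O)CC(C)C)C/C=C(\C)C[C@@H](O)[C@@H]12 | intermediate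
36 | mixed anhydride, (2S,3S)-2,3-dimethyloxirane-2-carboxylic 2,4,6-trichlorobenzoic anhydride | O=C(OC(=O)c1c(Cl)cc(Cl)cc1Cl)[C@@]1(C)O[C@H]1C | intermediate
37 | (3S,6R,7R,8R)-8β-[(2S,3S)-2,3-dimethyloxirane-2-carbonyloxy]-3β-(3-methylbutanoyloxy)germacra-1(10)E,4Z,11(13)-trien-12,6α-olide | C=C1C(=O)O[C@@H]2/C=C(/C)[C@@H](OC(=O)CC(C)C)C/C=C(\C)C[C@@H](OC(=O)[C@@]3(C)O[C@H]3C)[C@@H]12 | intermediate
38 | (1R,3S,6R,7R,8R,10R)-1β,10α-epoxy-8β-[(2S,3S)-2,3-dimethyloxirane-2-carbonyloxy]-3β-(3-methylbutanoyloxy)germacra-4Z,11(13)-dien-12,6α-olide (CNP0167461.1) | C=C1C(=O)O[C@@H]2/C=C(/C)[C@@H](OC(=O)CC(C)C)C[C@H]3O[C@]3(C)C[C@@H](OC(=O)[C@@]3(C)O[C@H]3C)[C@@H]12 | target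

**Step count**

Total: 28 steps. Longest linear sequence: 24 steps (propane-1,3-diol 5 through steps 4–9 to 13, then steps 11–28).

**Three steps most likely to fail, with fallbacks**

Step 13 (C8 selectivity of the ketone reduction). The facial bias of a ketone attached to the lactone ring is predicted, not measured, and could be low or reversed. The fallback sets out from 19 and comes back at 20. If reduction of 19 gives mainly the C8 epimer, (4R,5S)-4-{(1S,3E)-1-hydroxy-6-[(4-methoxyphenyl)methoxy]-3-methylhex-3-en-1-yl}-5-[(triphenylmethoxy)methyl]oxolan-2-one F1, the carbinol is inverted by SN2 instead of being re-reduced. A Mitsunobu reaction (chloroacetic acid, PPh3, diisopropyl azodicarboxylate, toluene, 0 °C) gives the inverted ester, (1R,3E)-6-[(4-methoxyphenyl)methoxy]-3-methyl-1-{(2S,3R)-5-oxo-2-[(triphenylmethoxy)methyl]oxolan-3-yl}hex-3-en-1-yl chloroacetate F2. Thiourea and NaHCO3 in EtOH at 50 °C then remove the chloroacetyl group without alkoxide base and return 20.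

Step 22 (ten-membered ring closure by CrCl2/NiCl2). Medium-ring closure may be outrun by oligomerisation or by decay of the β,γ-unsaturated aldehyde. The fallback sets out from 29 and comes back at 32, replacing the carbonyl addition by an intramolecular Stille acylation.
- Me3SnSnMe3 and Pd(PPh3)4 convert 29 into the vinylstannane, (4S,5S)-4-{(1R,3E)-1-[tert-butyl(dimethyl)silyl]oxy-6-hydroxy-3-methylhex-3-en-1-yl}-3-methylidene-5-[(1Z)-2-(trimethylstannyl)prop-1-en-1-yl]oxolan-2-one F3.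
- Dess–Martin periodinane, then NaClO2/NaH2PO4/2-methylbut-2-ene, give the acid, (3E,6R)-6-[tert-butyl(dimethyl)silyl]oxy-4-methyl-6-{(2S,3S)-4-methylidene-5-oxo-2-[(1Z)-2-(trimethylstannyl)prop-1-en-1-yl]oxolan-3-yl}hex-3-enoic acid F4.
- 1-Chloro-N,N,2-trimethylprop-1-en-1-amine gives the corresponding hex-3-enoyl chloride F5.
- Pd2(dba)3 and tri(2-furyl)phosphine in THF at 50 °C under high dilution close the ring directly to enone 32.

Steps 21–23 are bypassed and the route resumes at step 24.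

Step 28 (face selectivity of the final epoxidation). The peracid relies on the ring conformation alone and could give the other trans-oxirane. The fallback sets out from 35 and comes back at 38, using reagent control before the last esterification. Alcohol 35 is epoxidised with the D-fructose-derived Shi ketone and KHSO5 (as the triple salt 2KHSO5·KHSO4·K2SO4) in MeCN/dimethoxymethane/aqueous NaHCO3 buffer at about pH 8 and 0 °C. This dioxirane gives (R,R)-oxiranes from trans-trisubstituted alkenes and should deliver (1R,3S,6R,7R,8R,10R)-1β,10α-epoxy-8β-hydroxy-3β-(3-methylbutanoyloxy)germacra-4Z,11(13)-dien-12,6α-olide F6. F6 is then esterified with 4 under the conditions of step 27 to give 38.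

**Further compounds**

F1 | step 13 | (4R,5S)-4-{(1S,3E)-1-hydroxy-6-[(4-methoxyphenyl)methoxy]-3-methylhex-3-en-1-yl}-5-[(triphenylmethoxy)methyl]oxolan-2-one | O=C1O[C@H](COC(c2ccccc2)(c2ccccc2)c2ccccc2)[C@@H]([C@@H](O)C/C(C)=C/CCOCc2ccc(OC)cc2)C1
F2 | step 13 | (1R,3E)-6-[(4-methoxyphenyl)methoxy]-3-methyl-1-{(2S,3R)-5-oxo-2-[(triphenylmethoxy)methyl]oxolan-3-yl}hex-3-en-1-yl chloroacetate | O=C1O[C@H](COC(c2ccccc2)(c2ccccc2)c2ccccc2)[C@@H]([C@H](OC(=O)CCl)C/C(C)=C/CCOCc2ccc(OC)cc2)C1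
F3 | step 22 | (4S,5S)-4-{(1R,3E)-1-[tert-butyl(dimethyl)silyl]oxy-6-hydroxy-3-methylhex-3-en-1-yl}-3-methylidene-5-[(1Z)-2-(trimethylstannyl)prop-1-en-1-yl]oxolan-2-one | C=C1C(=O)O[C@H](/C=C(/C)[Sn](C)(C)C)[C@H]1[C@H](O[Si](C)(C)C(C)(C)C)C/C(C)=C/CCO
F4 | step 22 | (3E,6R)-6-[tert-butyl(dimethyl)silyl]oxy-4-methyl-6-{(2S,3S)-4-methylidene-5-oxo-2-[(1Z)-2-(trimethylstannyl)prop-1-en-1-yl]oxolan-3-yl}hex-3-enoic acid | C=C1C(=O)O[C@H](/C=C(/C)[Sn](C)(C)C)[C@H]1[C@H](O[Si](C)(C)C(C)(C)C)C/C(C)=C/CC(=O)O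
F5 | step 22 | (3E,6R)-6-[tert-butyl(dimethyl)silyl]oxy-4-methyl-6-{(2S,3S)-4-methylidene-5-oxo-2-[(1Z)-2-(trimethylstannyl)prop-1-en-1-yl]oxolan-3-yl}hex-3-enoyl chloride | C=C1C(=O)O[C@H](/C=C(/C)[Sn](C)(C)C)[C@H]1[C@H](O[Si](C)(C)C(C)(C)C)C/C(C)=C/CC(=O)Cl
F6 | step 28 | (1R,3S,6R,7R,8R,10R)-1β,10α-epoxy-8β-hydroxy-3β-(3-methylbutanoyloxy)germacra-4Z,11(13)-dien-12,6α-olide | C=C1C(=O)O[C@@H]2/C=C(/C)[C@@H](OC(=O)CC(C)C)C[C@H]3O[C@]3(C)C[C@@H](O)[C@@H]12
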